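Gambiriin C: a route through closure of the upper pyran ring at C4–C4a

The route does not couple two flavans. C4 of the upper unit is a methine between two phloroglucinol rings (C4a of the upper A ring and C8 of the catechin A ring), and their usual roles are exchanged. The catechin ring is attached first, as its 8-lithio derivative, to an acyclic aldehyde that already holds C2 and C3 (glycolate aldol) and carries the upper A ring only as an aryl ether on O1. Ionisation of the resulting carbinol gives a cation stabilised by the catechin ring; the tethered A ring then closes the upper pyran ring by C4–C4a bond formation and sets C4 (4β) anti to the C3 oxygen; the 4→8 connectivity is fixed beforehand by C8 bromination.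

Key step: step 11

Remark: the SMILES is read as epiafzelechin-(4β→8)-catechin, upper unit 2R,3R,4R (2,3-cis-3,4-trans), lower unit 2R,3S; all hydroxyl groups are carried as benzyl ethers so that one hydrogenolysis ends the route.

Step 1
Reactants: 1 (+)-catechin
Product: 2 5,7,3',4'-tetra-O-benzyl-(+)-catechin
Conditions: BnBr (4.4 equiv), K2CO3, DMF, 0 °C to rt
Reagents that add atoms: benzyl bromide, BrCc1ccccc1
Why: Williamson etherification of the four phenols; carbonate does not deprotonate the secondary 3-OH, which stays free, and no stereocentre is touched.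

Step 2
Reactants: 2 5,7,3',4'-tetra-O-benzyl-(+)-catechin
Product: 3 8-bromo-5,7,3',4'-tetra-O-benzyl-(+)-catechin
Conditions: NBS (1.0 equiv), CH2Cl2, −78 °C to rt
Reagents that add atoms: N-bromosuccinimide, O=C1CCC(=O)N1Br
Why: Electrophilic aromatic bromination, which in benzylated catechins is selective for C8 (flanked by O1 and O7) over C6; this step fixes the later 4→8 connectivity.

Step 3
Reactants: 3 8-bromo-5,7,3',4'-tetra-O-benzyl-(+)-catechin
Product: 5 8-bromo-3,5,7,3',4'-penta-O-benzyl-(+)-catechin [(2R,3S)-3,5,7-tris(benzyloxy)-2-[3,4-bis(benzyloxy)phenyl]-8-bromochromane], via sodium alkoxide 4 (not isolated)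
Conditions: NaH, BnBr, cat. Bu4NI, DMF, 0 °C to rt
Reagents that add atoms: benzyl bromide, BrCc1ccccc1
Why: Williamson etherification of the remaining secondary alcohol, which removes the only acidic proton before the halogen–lithium exchange of step 10.

Step 4
Reactants: 6 (S)-4-benzyloxazolidin-2-one; 7 (benzyloxy)acetyl chloride
Product: 9 (S)-4-benzyl-3-[(benzyloxy)acetyl]oxazolidin-2-one, via lithium oxazolidinide 8 (not isolated)
Conditions: n-BuLi, THF, −78 °C; then 7, −78 to 0 °C
Reagents that add atoms: none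
Why: N-Acylation of the lithiated auxiliary by the acid chloride, the standard entry to glycolyl imides.

Step 5
Reactants: 9 (S)-4-benzyl-3-[(benzyloxy)acetyl]oxazolidin-2-one; 10 4-(benzyloxy)benzaldehyde
Product: 13 (S)-4-benzyl-3-[(2S,3R)-2-(benzyloxy)-3-[4-(benzyloxy)phenyl]-3-hydroxypropanoyl]oxazolidin-2-one, via boron enolate 11 (not isolated), via boron aldolate 12 (not isolated)
Conditions: Bu2BOTf, Et3N, CH2Cl2, −78 to 0 °C; then 10, −78 to 0 °C; pH 7 buffer, MeOH, 30% H2O2, 0 °C
Reagents that add atoms: none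
Why: Evans syn-glycolate aldol, in which the (Z)-boron enolate reacts through a Zimmerman–Traxler chair on the face away from the benzyl group of the auxiliary; this should give the 2,3-syn (2S,3R) adduct, whose two centres become C3 and C2 of the upper unit (both R in flavan numbering, i.e. 2,3-cis).

Step 6
Reactants: 13 aldol adduct
Product: 14 (2S,3R)-2-(benzyloxy)-3-[4-(benzyloxy)phenyl]-3-hydroxy-N-methoxy-N-methylpropanamide
Conditions: MeNH(OMe)·HCl, AlMe3, CH2Cl2, −10 to 0 °C; aq. Rochelle salt
Reagents that add atoms: N,O-dimethylhydroxylamine hydrochloride, CNOC.Cl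
Why: Aluminium-amide transamination of the imide to the Weinreb amide, which is standard for syn-aldol adducts with a free β-hydroxyl and leaves both stereocentres untouched.

Step 7
Reactants: 15 5-bromoresorcinol
Product: 16 1,3-bis(benzyloxy)-5-bromobenzene
Conditions: BnBr (2.2 equiv), K2CO3, acetone, reflux
Reagents that add atoms: benzyl bromide, BrCc1ccccc1
Why: Williamson etherification of both phenols gives the upper A ring as an aryl bromide.

Step 8
Reactants: 14 Weinreb amide; 16 1,3-bis(benzyloxy)-5-bromobenzene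
Product: 17 (2S,3R)-2-(benzyloxy)-3-[4-(benzyloxy)phenyl]-3-[3,5-bis(benzyloxy)phenoxy]-N-methoxy-N-methylpropanamide
Conditions: RockPhos Pd G3 (5 mol%), Cs2CO3, toluene, 80 °C
Reagents that add atoms: none
Why: Buchwald–Hartwig C–O coupling of a secondary alcohol with an aryl bromide; the new bond is made at the aryl carbon, so the carbinol centre (future C2) is retained, the bulky biarylphosphine favours reductive elimination over β-hydride elimination, and the weak heterogeneous base should spare the amide.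

Step 9
Reactants: 17 O-aryl Weinreb amide
Product: 19 (2S,3R)-2-(benzyloxy)-3-[4-(benzyloxy)phenyl]-3-[3,5-bis(benzyloxy)phenoxy]propanal, via aluminium hemiaminal 18 (not isolated)
Conditions: DIBAL-H, THF, −78 °C; aq. Rochelle salt; used crude
Reagents that add atoms: none
Why: Weinreb amide reduction, in which the chelated tetrahedral intermediate releases the aldehyde only on work-up, so over-reduction and epimerisation of the α-alkoxy centre are avoided.

Step 10
Reactants: 5 8-bromo-penta-O-benzylcatechin; 19 aldehyde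
Product: 22 (1RS,2R,3R)-2-(benzyloxy)-3-[4-(benzyloxy)phenyl]-3-[3,5-bis(benzyloxy)phenoxy]-1-[(2R,3S)-3,5,7-tris(benzyloxy)-2-[3,4-bis(benzyloxy)phenyl]chroman-8-yl]propan-1-ol, via aryllithium 20 (not isolated), via lithium alkoxide 21 (not isolated)
Conditions: 5, t-BuLi (2.0 equiv), THF, −78 °C; then 19, −78 °C; H2O quench; filtration through Et3N-deactivated silica
Reagents that add atoms: none
Why: Bromine–lithium exchange followed by 1,2-addition of the 2,6-dioxygenated aryllithium to the aldehyde forms the C4–C8 bond; the new carbinol centre should form as a mixture, which does not matter because it is erased in step 11.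

Step 11
Reactants: 22 carbinol (both C1 epimers)
Product: 24 nona-O-benzyl gambiriin C [3,5,7,4'-tetra-O-benzylepiafzelechin-(4β→8)-3,5,7,3',4'-penta-O-benzylcatechin; upper unit 2R,3R,4R], via benzylic cation 23 (not isolated)
Conditions: BF3·OEt2 (0.3 equiv), CH2Cl2 (0.005 M), −78 to −30 °C
Reagents that add atoms: none
Why: BF3 ionises the carbinol (either epimer) to the 2,4,6-trioxygenated benzylic cation 23, in effect an O-alkylated quinone methide of the catechin A ring, which is captured by an ortho carbon of the tethered 3,5-bis(benzyloxy)phenyl ether and rearomatises by proton loss. This is an intramolecular Friedel–Crafts alkylation of an aryl ether by a benzylic cation, the reaction type by which 3-aryloxy-1-arylpropan-1-ols give 4-arylchromans and aryl 3-arylglycidyl ethers give trans-4-arylchroman-3-ols. The ring closed is the upper pyran ring (C4–C4a bond), 6-exo-trig at the cationic carbon, and the two ortho positions of the aryl ether are equivalent, so one constitution should result. C2 and C3 come unchanged from the aldol, and the new C4 centre is controlled by C3: allylic 1,3-strain with the two ortho oxygen substituents of the catechin ring holds C3–H in the plane of the cation, C3–OBn and C3–C2 then lie on opposite faces, and the arene, which is tied to C2, can only reach the face anti to OBn, giving the 3,4-trans (4β, 4R) product, the same sense as in capture of flavan-4-yl cations. The step needs chemoselective ionisation (only this carbinol is a trioxybenzylic alcohol), intramolecular capture in preference to attack by C6 of a second molecule (high dilution, six-membered transition state, very nucleophilic phloroglucinol ring) and suppression of proton loss from C3 (low temperature, non-basic counter-ion).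

Step 12
Reactants: 24 nona-O-benzyl gambiriin C
Product: 25 gambiriin C
Conditions: H2 (1 atm), 20% Pd(OH)2/C, THF/MeOH/H2O, rt
Reagents that add atoms: none
Why: Hydrogenolysis of all nine benzyl ethers under neutral conditions, which is standard for benzylated proanthocyanidins and should leave the interflavan bond, both pyran rings and all five stereocentres intact.

Compound list
1 | (+)-catechin, (2R,3S) | Oc1cc(O)c2c(c1)O[C@H](c1ccc(O)c(O)c1)[C@@H](O)C2 | starting material
2 | 5,7,3',4'-tetra-O-benzyl-(+)-catechin | O(Cc1ccccc1)c1cc(OCc3ccccc3)c2c(c1)O[C@H](c1ccc(OCc3ccccc3)c(OCc3ccccc3)c1)[C@@H](O)C2 | intermediate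
3 | 8-bromo-5,7,3',4'-tetra-O-benzyl-(+)-catechin | O(Cc1ccccc1)c1cc(OCc3ccccc3)c2c(c1Br)O[C@H](c1ccc(OCc3ccccc3)c(OCc3ccccc3)c1)[C@@H](O)C2 | intermediate
4 | sodium 3-alkoxide of 3 | O(Cc1ccccc1)c1cc(OCc3ccccc3)c2c(c1Br)O[C@H](c1ccc(OCc3ccccc3)c(OCc3ccccc3)c1)[C@@H](O[Na])C2 | intermediate
5 | 8-bromo-3,5,7,3',4'-penta-O-benzyl-(+)-catechin | O(Cc1ccccc1)c1cc(OCc3ccccc3)c2c(c1Br)O[C@H](c1ccc(OCc3ccccc3)c(OCc3ccccc3)c1)[C@@H](OCc1ccccc1)C2 | intermediate
6 | (S)-4-benzyloxazolidin-2-one | O=C1OC[C@H](Cc2ccccc2)N1 | starting material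
7 | (benzyloxy)acetyl chloride | O=C(Cl)COCc1ccccc1 | starting material
8 | N-lithio derivative of 6 | O=C1OC[C@H](Cc2ccccc2)N1[Li] | intermediate
9 | (S)-4-benzyl-3-[(benzyloxy)acetyl]oxazolidin-2-one | O=C1OC[C@H](Cc2ccccc2)N1C(=O)COCc1ccccc1 | intermediate
10 | 4-(benzyloxy)benzaldehyde | O=Cc1ccc(OCc2ccccc2)cc1 | starting material
11 | (Z)-dibutylboron enolate of 9 | O=C1OC[C@H](Cc2ccccc2)N1/C(OB(CCCC)CCCC)=C/OCc1ccccc1 | intermediate
12 | dibutylboron aldolate of 13 | O=C1OC[C@H](Cc2ccccc2)N1C(=O)[C@@H](OCc1ccccc1)[C@H](OB(CCCC)CCCC)c1ccc(OCc2ccccc2)cc1 | intermediate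
13 | (S)-4-benzyl-3-[(2S,3R)-2-(benzyloxy)-3-[4-(benzyloxy)phenyl]-3-hydroxypropanoyl]oxazolidin-2-one | O=C1OC[C@H](Cc2ccccc2)N1C(=O)[C@@H](OCc1ccccc1)[C@H](O)c1ccc(OCc2ccccc2)cc1 | intermediate
14 | (2S,3R)-2-(benzyloxy)-3-[4-(benzyloxy)phenyl]-3-hydroxy-N-methoxy-N-methylpropanamide | CON(C)C(=O)[C@@H](OCc1ccccc1)[C@H](O)c1ccc(OCc2ccccc2)cc1 | intermediate
15 | 5-bromoresorcinol (5-bromobenzene-1,3-diol) | Oc1cc(O)cc(Br)c1 | starting material
16 | 1,3-bis(benzyloxy)-5-bromobenzene | Brc1cc(OCc2ccccc2)cc(OCc2ccccc2)c1 | intermediate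
17 | (2S,3R)-2-(benzyloxy)-3-[4-(benzyloxy)phenyl]-3-[3,5-bis(benzyloxy)phenoxy]-N-methoxy-N-methylpropanamide | CON(C)C(=O)[C@@H](OCc1ccccc1)[C@H](Oc1cc(OCc2ccccc2)cc(OCc2ccccc2)c1)c1ccc(OCc2ccccc2)cc1 | intermediate
18 | diisobutylaluminium hemiaminal from 17 (hemiaminal carbon unspecified) | CON(C)C(O[Al](CC(C)C)CC(C)C)[C@@H](OCc1ccccc1)[C@H](Oc1cc(OCc2ccccc2)cc(OCc2ccccc2)c1)c1ccc(OCc2ccccc2)cc1 | intermediate
19 | (2S,3R)-2-(benzyloxy)-3-[4-(benzyloxy)phenyl]-3-[3,5-bis(benzyloxy)phenoxy]propanal | O=C[C@@H](OCc1ccccc1)[C@H](Oc1cc(OCc2ccccc2)cc(OCc2ccccc2)c1)c1ccc(OCc2ccccc2)cc1 | intermediate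
20 | 8-lithio-3,5,7,3',4'-penta-O-benzylcatechin | O(Cc1ccccc1)c1cc(OCc3ccccc3)c2c(c1[Li])O[C@H](c1ccc(OCc3ccccc3)c(OCc3ccccc3)c1)[C@@H](OCc1ccccc1)C2 | intermediate
21 | lithium alkoxide of 22 (carbinol carbon unspecified) | [Li]OC(c1c(OCc2ccccc2)cc(OCc2ccccc2)c2c1O[C@H](c1ccc(OCc3ccccc3)c(OCc3ccccc3)c1)[C@@H](OCc1ccccc1)C2)[C@@H](OCc1ccccc1)[C@H](Oc1cc(OCc2ccccc2)cc(OCc2ccccc2)c1)c1ccc(OCc2ccccc2)cc1 | intermediate
22 | (1RS,2R,3R)-2-(benzyloxy)-3-[4-(benzyloxy)phenyl]-3-[3,5-bis(benzyloxy)phenoxy]-1-[penta-O-benzylcatechin-8-yl]propan-1-ol | OC(c1c(OCc2ccccc2)cc(OCc2ccccc2)c2c1O[C@H](c1ccc(OCc3ccccc3)c(OCc3ccccc3)c1)[C@@H](OCc1ccccc1)C2)[C@@H](OCc1ccccc1)[C@H](Oc1cc(OCc2ccccc2)cc(OCc2ccccc2)c1)c1ccc(OCc2ccccc2)cc1 | intermediate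
23 | benzylic cation from 22 (cationic carbon = future C4) | [CH+](c1c(OCc2ccccc2)cc(OCc2ccccc2)c2c1O[C@H](c1ccc(OCc3ccccc3)c(OCc3ccccc3)c1)[C@@H](OCc1ccccc1)C2)[C@@H](OCc1ccccc1)[C@H](Oc1cc(OCc2ccccc2)cc(OCc2ccccc2)c1)c1ccc(OCc2ccccc2)cc1 | intermediate
24 | nona-O-benzyl gambiriin C, 3,5,7,4'-tetra-O-benzylepiafzelechin-(4β→8)-3,5,7,3',4'-penta-O-benzylcatechin | c1ccccc1COc1ccc([C@H]2Oc3cc(OCc5ccccc5)cc(OCc5ccccc5)c3[C@H](c3c(OCc5ccccc5)cc(OCc5ccccc5)c4c3O[C@H](c3ccc(OCc5ccccc5)c(OCc5ccccc5)c3)[C@@H](OCc3ccccc3)C4)[C@H]2OCc2ccccc2)cc1 | intermediate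
25 | gambiriin C, epiafzelechin-(4β→8)-catechin | Oc1ccc([C@H]2Oc3cc(O)cc(O)c3[C@H](c3c(O)cc(O)c4c3O[C@H](c3ccc(O)c(O)c3)[C@@H](O)C4)[C@H]2O)cc1 | target

Total step count: 12. Longest linear sequence: 8 steps (steps 4, 5, 6, 8, 9, 10, 11, 12 from 6).

Steps most likely to fail

Step 11 (key step). The ring closure may show poor facial selectivity at the cationic carbon (3,4-cis epimer), the cation may lose the C3 proton to give an enol ether, or it may alkylate C6 of a second molecule. The fallback sets out from aldehyde 19 and the tetrabenzyl ether 2 and comes back to the route at 25. Aldehyde 19 is first cyclised on its own with CSA in CH2Cl2/MeOH: the aldehyde, as its acetal-derived oxocarbenium ion, alkylates the same aryl ether ring and the resulting flavan-4-yl cation is capped by methanol. This should give 3,5,7,4'-tetra-O-benzyl-4-methoxyepiafzelechin F1 as a mixture of C4 epimers. F1 is then coupled with an excess of 2 under TMSOTf in CH2Cl2 at −78 °C, the established Lewis-acid interflavan coupling, in which the nucleophile enters C4 trans to the 3-benzyloxy group and the lower unit reacts mainly at C8. This should give the octa-O-benzyl dimer F2 with a free 3-OH in the lower unit, and hydrogenolysis of F2 under the conditions of step 12 should give 25.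

Step 8. The palladium alkoxide may undergo β-hydride elimination (oxidation of the benzylic carbinol, reduction of the aryl bromide), and the β-hydroxy amide may suffer retro-aldol cleavage or epimerisation under the basic coupling conditions. The fallback sets out from aldol adduct 13 and comes back at aldehyde 19; the carbonyl group is removed before the arylation and restored afterwards. Reductive cleavage of the auxiliary with LiBH4 (THF, MeOH, 0 °C) should give (1R,2R)-2-(benzyloxy)-1-[4-(benzyloxy)phenyl]propane-1,3-diol F3. Selective silylation of the primary hydroxyl (TBDPSCl, imidazole, CH2Cl2, 0 °C) should give the mono-silyl ether F4. This base-stable secondary alcohol is then coupled with 16 under the palladium conditions of step 8 at higher temperature to give the aryl ether F5. Desilylation (TBAF, THF) gives (2R,3R)-2-(benzyloxy)-3-[4-(benzyloxy)phenyl]-3-[3,5-bis(benzyloxy)phenoxy]propan-1-ol F6, and Dess–Martin oxidation (NaHCO3, CH2Cl2) gives 19.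

Step 10. The hindered, basic aryllithium may deprotonate the α-alkoxy aldehyde, which is followed by β-elimination of the aryloxide; incomplete exchange or benzylic metalation of a benzyl ether may also interfere. The fallback sets out from Weinreb amide 17 and bromide 5 and comes back at carbinol 22; the C4–C8 bond is made by acylation instead of aldehyde addition. Aryllithium 20, generated from 5 as in step 10, is added to 17 at −78 °C; the chelated tetrahedral adduct is less prone to enolisation and cannot add twice, and on work-up it should give the aryl ketone F7. Reduction of F7 with NaBH4/CeCl3 (MeOH/THF, 0 °C) then gives 22; the configuration of the carbinol is immaterial.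

Further compounds
F1 | step 11 | 3,5,7,4'-tetra-O-benzyl-4-methoxyepiafzelechin (2R,3R; C4 epimers) | COC1[C@@H](OCc2ccccc2)[C@H](Oc2cc(OCc3ccccc3)cc(OCc3ccccc3)c12)c1ccc(OCc2ccccc2)cc1
F2 | step 11 | 3,5,7,4'-tetra-O-benzylepiafzelechin-(4β→8)-5,7,3',4'-tetra-O-benzylcatechin | c1ccccc1COc1ccc([C@H]2Oc3cc(OCc5ccccc5)cc(OCc5ccccc5)c3[C@H](c3c(OCc5ccccc5)cc(OCc5ccccc5)c4c3O[C@H](c3ccc(OCc5ccccc5)c(OCc5ccccc5)c3)[C@@H](O)C4)[C@H]2OCc2ccccc2)cc1
F3 | step 8 | (1R,2R)-2-(benzyloxy)-1-[4-(benzyloxy)phenyl]propane-1,3-diol | OC[C@@H](OCc1ccccc1)[C@H](O)c1ccc(OCc2ccccc2)cc1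
F4 | step 8 | (1R,2R)-2-(benzyloxy)-1-[4-(benzyloxy)phenyl]-3-[(tert-butyldiphenylsilyl)oxy]propan-1-ol | CC(C)(C)[Si](c1ccccc1)(c1ccccc1)OC[C@@H](OCc1ccccc1)[C@H](O)c1ccc(OCc2ccccc2)cc1
F5 | step 8 | tert-butyl[(2R,3R)-2-(benzyloxy)-3-[4-(benzyloxy)phenyl]-3-[3,5-bis(benzyloxy)phenoxy]propoxy]diphenylsilane | CC(C)(C)[Si](c1ccccc1)(c1ccccc1)OC[C@@H](OCc1ccccc1)[C@H](Oc1cc(OCc2ccccc2)cc(OCc2ccccc2)c1)c1ccc(OCc2ccccc2)cc1
F6 | step 8 | (2R,3R)-2-(benzyloxy)-3-[4-(benzyloxy)phenyl]-3-[3,5-bis(benzyloxy)phenoxy]propan-1-ol | OC[C@@H](OCc1ccccc1)[C@H](Oc1cc(OCc2ccccc2)cc(OCc2ccccc2)c1)c1ccc(OCc2ccccc2)cc1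
F7 | step 10 | 2-(benzyloxy)-3-[4-(benzyloxy)phenyl]-3-[3,5-bis(benzyloxy)phenoxy]-1-[penta-O-benzylcatechin-8-yl]propan-1-one (configuration as in 17) | O=C(c1c(OCc2ccccc2)cc(OCc2ccccc2)c2c1O[C@H](c1ccc(OCc3ccccc3)c(OCc3ccccc3)c1)[C@@H](OCc1ccccc1)C2)[C@@H](OCc1ccccc1)[C@H](Oc1cc(OCc2ccccc2)cc(OCc2ccccc2)c1)c1ccc(OCc2ccccc2)cc1
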